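**Plan**
1. Retrosynthetic cuts, in order: the aryl–CH2 bond and the C4'–O bond of the oxolane (aryl Grignard on a spiro-epoxide made from a 4-methylene oxolane); O1'–C5' and C2'–C3' of the oxolane (cyclodehydration; allylboration–lactonisation of a benzofuran aldehyde); then, together, O1–C7a and C2–C3 of the dihydrobenzofuran.
2. Forward: fluoro nitrile arene → (E)-γ-aryl allylboronate → dihydrobenzofuran ring in one operation with O-benzylvanillin → vinyl to CH2OH and nitrile to CHO → oxolane ring → epoxide → arylmethyl group → deprotection.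
3. Enabling feature: O1 and C2 are an aldehyde (vanillin) in disguise; C3 is benzylic on C3a and can be the γ-carbon of an allylboronate whose vinyl group is a masked CH2OH; C7a is para to C5, so the future oxolane carbon C2', carried on C5 as a nitrile, activates a fluoride on C7a for displacement by the new alkoxide.
4. Stereochemistry: C2/C3 (cis) from (R)-TRIP and the (E)-boronate (anti adduct); C2'/C3' (cis) from (R)-TRIP and a boronate whose γ-substituent is cis to CH2B (syn adduct); C4' from epoxidation anti to the two cis substituents of the methylene oxolane.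
5. The helpers (fluoride, nitrile, vinyl, lactone carbonyl) are all consumed or converted on the way to the target.

Key step: step 4

Assumption: (R)-TRIP is taken to expose the Re face of an aryl aldehyde to the γ-aryl and the 2-alkoxycarbonyl allyl pinacol boronates as it does to allyl and crotyl pinacol boronates.

Abbreviations: TBS = tert-butyldimethylsilyl; Bn = benzyl; (R)-TRIP = (R)-3,3'-bis(2,4,6-triisopropylphenyl)-1,1'-binaphthyl-2,2'-diyl hydrogen phosphate; Ar1 = (2R,3R)-2-[4-(benzyloxy)-3-methoxyphenyl]-3-{[(tert-butyldimethylsilyl)oxy]methyl}-7-methoxy-2,3-dihydro-1-benzofuran-5-yl.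

**Step 1**
Reactants: 1 3-bromo-4-hydroxy-5-methoxybenzonitrile
Product: 3 3-bromo-4-fluoro-5-methoxybenzonitrile, via aryloxyimidazolium bifluoride 2 (not isolated)
Conditions: PhenoFluor, CsF, toluene, 110 °C
Reagents that add atoms: PhenoFluor, FC1(F)N(c2c(C(C)C)cccc2C(C)C)C=CN1c1c(C(C)C)cccc1C(C)C; caesium fluoride, [Cs+].[F-] (its fluoride pools with that of the reagent)
Why: Deoxyfluorination of a phenol, in which the aryloxyimidazolium bifluoride 2 undergoes concerted nucleophilic aromatic substitution at the ipso carbon, made easy by the para nitrile, to give the aryl fluoride that the key step needs as leaving group.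

**Step 2**
Reactants: 3 3-bromo-4-fluoro-5-methoxybenzonitrile
Product: 4 3-ethenyl-4-fluoro-5-methoxybenzonitrile
Conditions: vinylboronic acid pinacol ester, PdCl2(dppf) (5 mol %), CsF, dioxane, 85 °C
Reagents that add atoms: vinylboronic acid pinacol ester, C=CB1OC(C)(C)C(C)(C)O1
Why: Suzuki–Miyaura coupling at the C–Br bond, which zerovalent palladium enters far more readily than C–F, with anhydrous fluoride as base so that the activated aryl fluoride is not hydrolysed.

**Step 3**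
Reactants: 4 3-ethenyl-4-fluoro-5-methoxybenzonitrile
Product: 5 4-fluoro-3-methoxy-5-[(1E)-3-(4,4,5,5-tetramethyl-1,3,2-dioxaborolan-2-yl)prop-1-en-1-yl]benzonitrile
Conditions: allylboronic acid pinacol ester (3 equiv), second-generation Grubbs catalyst RuCl2(=CHPh)(PCy3)(H2IMes) (5 mol %), CH2Cl2, 40 °C
Reagents that add atoms: allylboronic acid pinacol ester, C=CCB1OC(C)(C)C(C)(C)O1
Why: Olefin cross-metathesis of a styrene with allyl pinacol boronate, which should give the conjugated (E)-alkene as the favoured isomer with loss of ethene.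

**Step 4**
Reactants: 5 4-fluoro-3-methoxy-5-[(1E)-3-(4,4,5,5-tetramethyl-1,3,2-dioxaborolan-2-yl)prop-1-en-1-yl]benzonitrile; 6 4-(benzyloxy)-3-methoxybenzaldehyde
Product: 9 (2R,3S)-2-[4-(benzyloxy)-3-methoxyphenyl]-3-ethenyl-7-methoxy-2,3-dihydro-1-benzofuran-5-carbonitrile (2,3-cis), via homoallyl pinacol borate 7 (not isolated), via potassium alkoxide 8 (not isolated)
Conditions: (R)-TRIP (5 mol %), 4 Å molecular sieves, toluene, −30 °C → rt; then KOtBu (1.2 equiv), THF, 0 °C → rt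
Reagents that add atoms: none
Why: The phosphoric acid hydrogen-bonds to a boronate oxygen and to the formyl hydrogen of 6 and steers a closed six-membered chair in which the γ-carbon of the (E)-boronate (future C3) adds to the aldehyde carbon (future C2) to give the anti borate 7; tert-butoxide then passes to boron and frees alkoxide 8, whose oxygen displaces fluoride at C7a through a Meisenheimer complex stabilised by the para nitrile (addition–elimination). The closest known reactions are the chiral-phosphoric-acid-catalysed crotylboration of aryl aldehydes with pinacol boronates and the closure of 2-(2-fluoroaryl)ethanol alkoxides to dihydrobenzofurans. The dihydrofuran ring closes by 5-exo-trig attack of O1 on the ipso carbon C7a followed by loss of fluoride, so O1–C7a and C3–C2 are both made in this one operation. C2 is set by the catalyst, (R)-TRIP exposing the Re face of the aldehyde, and C3 is set relative to C2 by the (E)-alkene geometry through the chair (aryl pseudo-equatorial, anti adduct), which maps onto the cis-2,3 ring because the fluoride displacement touches neither stereocentre. The step needs E-geometry in 5, O-arylation faster than tert-butoxide attack on the ring, and no deprotonation at the allylic and benzylic C3–H; these are secured by the E-selective metathesis, by the intramolecular five-ring closure against a hindered external base, and by barely more than one equivalent of base in THF at or below room temperature.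

**Step 5**
Reactants: 9 (2R,3S)-2-[4-(benzyloxy)-3-methoxyphenyl]-3-ethenyl-7-methoxy-2,3-dihydro-1-benzofuran-5-carbonitrile
Product: 12 (2R,3R)-2-[4-(benzyloxy)-3-methoxyphenyl]-3-(hydroxymethyl)-7-methoxy-2,3-dihydro-1-benzofuran-5-carbonitrile, via secondary ozonide 10 (not isolated), via aldehyde 11 (not isolated)
Conditions: O3, CH2Cl2, −78 °C; then NaBH4, MeOH, −78 → 0 °C
Reagents that add atoms: ozone, [O-][O+]=O
Why: Ozonolysis with reductive work-up, in which the terminal alkene reacts far faster than the arenes and borohydride reduces ozonide 10 and aldehyde 11 in the cold before the cis α-aryl aldehyde can epimerise, so C3 is kept.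

**Step 6**
Reactants: 12 (2R,3R)-2-[4-(benzyloxy)-3-methoxyphenyl]-3-(hydroxymethyl)-7-methoxy-2,3-dihydro-1-benzofuran-5-carbonitrile
Product: 13 (2R,3R)-2-[4-(benzyloxy)-3-methoxyphenyl]-3-{[(tert-butyldimethylsilyl)oxy]methyl}-7-methoxy-2,3-dihydro-1-benzofuran-5-carbonitrile
Conditions: TBSCl, imidazole, DMF, rt
Reagents that add atoms: tert-butyldimethylsilyl chloride, CC(C)(C)[Si](C)(C)Cl
Why: Silyl ether formation at the primary alcohol, to keep this hydroxyl out of the later reduction, Mitsunobu and Grignard steps.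

**Step 7**
Reactants: 13 (2R,3R)-2-[4-(benzyloxy)-3-methoxyphenyl]-3-{[(tert-butyldimethylsilyl)oxy]methyl}-7-methoxy-2,3-dihydro-1-benzofuran-5-carbonitrile
Product: 15 (2R,3R)-2-[4-(benzyloxy)-3-methoxyphenyl]-3-{[(tert-butyldimethylsilyl)oxy]methyl}-7-methoxy-2,3-dihydro-1-benzofuran-5-carbaldehyde (Ar1–CHO), via N-aluminio aldimine 14 (not isolated)
Conditions: iBu2AlH (1.5 equiv), toluene, −78 °C; then aqueous potassium sodium tartrate
Reagents that add atoms: water, O
Why: Partial reduction of a nitrile by one hydride to the N-aluminio aldimine 14, which is stable in the cold and is hydrolysed to the aldehyde on work-up, so the activating nitrile becomes the future oxolane carbon C2'.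

**Step 8**
Reactants: 16 [(tert-butyldimethylsilyl)oxy]acetaldehyde; 17 methyl acrylate
Product: 18 methyl 4-[(tert-butyldimethylsilyl)oxy]-3-hydroxy-2-methylidenebutanoate (racemic)
Conditions: DABCO (0.5 equiv), dioxane–water, rt
Reagents that add atoms: none
Why: Morita–Baylis–Hillman reaction of an α-silyloxy aldehyde with an acrylate under nucleophilic amine catalysis; the new carbinol centre is racemic and is erased in step 10.

**Step 9**
Reactants: 18 methyl 4-[(tert-butyldimethylsilyl)oxy]-3-hydroxy-2-methylidenebutanoate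
Product: 19 methyl 3-(acetyloxy)-4-[(tert-butyldimethylsilyl)oxy]-2-methylidenebutanoate (racemic)
Conditions: Ac2O, pyridine, DMAP (cat.), CH2Cl2, 0 °C
Reagents that add atoms: acetic anhydride, CC(=O)OC(C)=O
Why: DMAP-catalysed acetylation turns the secondary allylic alcohol into a leaving group.

**Step 10**
Reactants: 19 methyl 3-(acetyloxy)-4-[(tert-butyldimethylsilyl)oxy]-2-methylidenebutanoate
Product: 20 methyl (2E)-4-[(tert-butyldimethylsilyl)oxy]-2-[(4,4,5,5-tetramethyl-1,3,2-dioxaborolan-2-yl)methyl]but-2-enoate (CH2B cis to CH2OTBS)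
Conditions: B2pin2, CuCl (10 mol %), KOAc, DMF, rt
Reagents that add atoms: bis(pinacolato)diboron, CC1(C)OB(OC1(C)C)B1OC(C)(C)C(C)(C)O1
Why: Copper-mediated borylation of a Morita–Baylis–Hillman acetate with allylic transposition (SN2'), which should give the trisubstituted enoate with the ester trans to the silyloxymethyl group, so that CH2B and the γ-substituent are cis as a syn-selective allylboration requires.

**Step 11**
Reactants: 15 Ar1–CHO; 20 methyl (2E)-4-[(tert-butyldimethylsilyl)oxy]-2-[(4,4,5,5-tetramethyl-1,3,2-dioxaborolan-2-yl)methyl]but-2-enoate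
Product: 22 (4R,5R)-5-Ar1-4-{[(tert-butyldimethylsilyl)oxy]methyl}-3-methylideneoxolan-2-one (4,5-cis), via homoallyl pinacol borate 21 (not isolated)
Conditions: (R)-TRIP (10 mol %), 4 Å molecular sieves, toluene, rt → 45 °C
Reagents that add atoms: none
Why: Chiral-phosphoric-acid-catalysed allylboration through a closed chair followed by lactonisation of borate 21 onto the ester; the γ-substituent cis to CH2B sits pseudo-axial and gives the syn adduct, hence the cis lactone, and (R)-TRIP sets C2' as R by Re-face addition, independent of the remote stereocentres.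

**Step 12**
Reactants: 22 (4R,5R)-5-Ar1-4-{[(tert-butyldimethylsilyl)oxy]methyl}-3-methylideneoxolan-2-one
Product: 23 (1R,2R)-1-Ar1-2-{[(tert-butyldimethylsilyl)oxy]methyl}-3-methylidenebutane-1,4-diol
Conditions: iBu2AlH (4 equiv), CH2Cl2, −78 → 0 °C; then aqueous potassium sodium tartrate
Reagents that add atoms: none
Why: 1,2-Reduction of the α-methylene lactone by the aluminium hydride to the allylic 1,4-diol, without touching C2' or C3'.

**Step 13**
Reactants: 23 (1R,2R)-1-Ar1-2-{[(tert-butyldimethylsilyl)oxy]methyl}-3-methylidenebutane-1,4-diol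
Product: 24 (2R,3R)-2-Ar1-3-{[(tert-butyldimethylsilyl)oxy]methyl}-4-methylideneoxolane (2,3-cis)
Conditions: PPh3, DIAD, THF, 0 °C → rt
Reagents that add atoms: none
Why: Mitsunobu cyclodehydration, in which the less hindered primary allylic hydroxyl is activated as its oxyphosphonium salt and displaced by the secondary benzylic hydroxyl in a 5-exo-tet closure, so the C–O bond at C2' is not broken and its configuration is kept.

**Step 14**
Reactants: 24 (2R,3R)-2-Ar1-3-{[(tert-butyldimethylsilyl)oxy]methyl}-4-methylideneoxolane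
Product: 25 (3R,6R,7R)-6-Ar1-7-{[(tert-butyldimethylsilyl)oxy]methyl}-1,5-dioxaspiro[2.4]heptane
Conditions: mCPBA, NaHCO3, CH2Cl2, 0 °C
Reagents that add atoms: 3-chloroperoxybenzoic acid, OOC(=O)c1cccc(Cl)c1
Why: Prilezhaev epoxidation of the 1,1-disubstituted alkene from the face opposite to the cis aryl and silyloxymethyl groups on C2' and C3', which places the new oxygen on C4' trans to both and sets C4'.

**Step 15**
Reactants: 25 (3R,6R,7R)-6-Ar1-7-{[(tert-butyldimethylsilyl)oxy]methyl}-1,5-dioxaspiro[2.4]heptane; 26 1-(benzyloxy)-4-bromo-2-methoxybenzene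
Product: 28 (3S,4R,5R)-3-[4-(benzyloxy)-3-methoxybenzyl]-5-Ar1-4-{[(tert-butyldimethylsilyl)oxy]methyl}oxolan-3-ol, via aryl Grignard reagent 27 (not isolated)
Conditions: 26 (3 equiv), Mg, THF, rt; then CuI (10 mol %), 25, THF, −40 → 0 °C
Reagents that add atoms: none
Why: Copper-catalysed opening of the spiro-epoxide by the aryl Grignard reagent at the unsubstituted CH2 (SN2), which installs the arylmethyl group and frees the tertiary alcohol without touching C4'.

**Step 16**
Reactants: 28 (3S,4R,5R)-3-[4-(benzyloxy)-3-methoxybenzyl]-5-Ar1-4-{[(tert-butyldimethylsilyl)oxy]methyl}oxolan-3-ol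
Product: 29 (3S,4R,5R)-3-[4-(benzyloxy)-3-methoxybenzyl]-5-[(2R,3R)-2-[4-(benzyloxy)-3-methoxyphenyl]-3-(hydroxymethyl)-7-methoxy-2,3-dihydro-1-benzofuran-5-yl]-4-(hydroxymethyl)oxolan-3-ol
Conditions: Bu4NF, THF, 0 °C → rt
Reagents that add atoms: none
Why: Fluoride-induced cleavage of the two primary silyl ethers (desilylation), which leaves all stereocentres and the benzyl ethers alone.

**Step 17**
Reactants: 29 (3S,4R,5R)-3-[4-(benzyloxy)-3-methoxybenzyl]-5-[(2R,3R)-2-[4-(benzyloxy)-3-methoxyphenyl]-3-(hydroxymethyl)-7-methoxy-2,3-dihydro-1-benzofuran-5-yl]-4-(hydroxymethyl)oxolan-3-ol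
Product: 30 (3S,4R,5R)-5-[(2R,3R)-2-(4-hydroxy-3-methoxyphenyl)-3-(hydroxymethyl)-7-methoxy-2,3-dihydro-1-benzofuran-5-yl]-3-[(4-hydroxy-3-methoxyphenyl)methyl]-4-(hydroxymethyl)oxolan-3-ol (CNP0284796.1)
Conditions: H2 (1 atm), 10% Pd/C, EtOAc, rt, stopped at full conversion
Reagents that add atoms: none
Why: Hydrogenolysis of the two aryl benzyl ethers over palladium, which should be much faster than cleavage of the ring benzylic C–O bonds of the dihydrobenzofuran and the oxolane.

**Compound list**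
1 | 3-bromo-4-hydroxy-5-methoxybenzonitrile | N#Cc1cc(Br)c(O)c(OC)c1 | starting material
2 | 2-(2-bromo-4-cyano-6-methoxyphenoxy)-1,3-bis(2,6-diisopropylphenyl)imidazolium hydrogen difluoride (not isolated) | N#Cc1cc(Br)c(OC2=[N+](c3c(C(C)C)cccc3C(C)C)C=CN2c2c(C(C)C)cccc2C(C)C)c(OC)c1.F.[F-] | intermediate
3 | 3-bromo-4-fluoro-5-methoxybenzonitrile | N#Cc1cc(Br)c(F)c(OC)c1 | intermediate
4 | 3-ethenyl-4-fluoro-5-methoxybenzonitrile | N#Cc1cc(C=C)c(F)c(OC)c1 | intermediate
5 | 4-fluoro-3-methoxy-5-[(1E)-3-(4,4,5,5-tetramethyl-1,3,2-dioxaborolan-2-yl)prop-1-en-1-yl]benzonitrile | N#Cc1cc(/C=C/CB2OC(C)(C)C(C)(C)O2)c(F)c(OC)c1 | intermediate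
6 | 4-(benzyloxy)-3-methoxybenzaldehyde | O=Cc1ccc(OCc2ccccc2)c(OC)c1 | starting material
7 | 3-{(3S,4R)-4-[4-(benzyloxy)-3-methoxyphenyl]-4-[(4,4,5,5-tetramethyl-1,3,2-dioxaborolan-2-yl)oxy]but-1-en-3-yl}-4-fluoro-5-methoxybenzonitrile (not isolated) | N#Cc1cc(OC)c(F)c(c1)[C@H](C=C)[C@H](c1ccc(OCc2ccccc2)c(OC)c1)OB1OC(C)(C)C(C)(C)O1 | intermediate
8 | potassium (1R,2S)-1-[4-(benzyloxy)-3-methoxyphenyl]-2-(5-cyano-2-fluoro-3-methoxyphenyl)but-3-en-1-olate (not isolated) | N#Cc1cc(OC)c(F)c(c1)[C@H](C=C)[C@H](c1ccc(OCc2ccccc2)c(OC)c1)[O-].[K+] | intermediate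
9 | (2R,3S)-2-[4-(benzyloxy)-3-methoxyphenyl]-3-ethenyl-7-methoxy-2,3-dihydro-1-benzofuran-5-carbonitrile | N#Cc1cc(OC)c2c(c1)[C@H](C=C)[C@H](c1ccc(OCc3ccccc3)c(OC)c1)O2 | intermediate
10 | (2R,3S)-2-[4-(benzyloxy)-3-methoxyphenyl]-7-methoxy-3-(1,2,4-trioxolan-3-yl)-2,3-dihydro-1-benzofuran-5-carbonitrile, both epimers at the trioxolane carbon (not isolated) | N#Cc1cc(OC)c2c(c1)[C@H](C1OCOO1)[C@H](c1ccc(OCc3ccccc3)c(OC)c1)O2 | intermediate
11 | (2R,3S)-2-[4-(benzyloxy)-3-methoxyphenyl]-3-formyl-7-methoxy-2,3-dihydro-1-benzofuran-5-carbonitrile (not isolated) | N#Cc1cc(OC)c2c(c1)[C@H](C=O)[C@H](c1ccc(OCc3ccccc3)c(OC)c1)O2 | intermediate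
12 | (2R,3R)-2-[4-(benzyloxy)-3-methoxyphenyl]-3-(hydroxymethyl)-7-methoxy-2,3-dihydro-1-benzofuran-5-carbonitrile | N#Cc1cc(OC)c2c(c1)[C@H](CO)[C@H](c1ccc(OCc3ccccc3)c(OC)c1)O2 | intermediate
13 | (2R,3R)-2-[4-(benzyloxy)-3-methoxyphenyl]-3-{[(tert-butyldimethylsilyl)oxy]methyl}-7-methoxy-2,3-dihydro-1-benzofuran-5-carbonitrile | N#Cc1cc(OC)c2c(c1)[C@H](CO[Si](C)(C)C(C)(C)C)[C@H](c1ccc(OCc3ccccc3)c(OC)c1)O2 | intermediate
14 | N-(diisobutylalumanyl) aldimine of 15 (not isolated) | CC(C)C[Al](CC(C)C)N=Cc1cc(OC)c2c(c1)[C@H](CO[Si](C)(C)C(C)(C)C)[C@H](c1ccc(OCc3ccccc3)c(OC)c1)O2 | intermediate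
15 | (2R,3R)-2-[4-(benzyloxy)-3-methoxyphenyl]-3-{[(tert-butyldimethylsilyl)oxy]methyl}-7-methoxy-2,3-dihydro-1-benzofuran-5-carbaldehyde | O=Cc1cc(OC)c2c(c1)[C@H](CO[Si](C)(C)C(C)(C)C)[C@H](c1ccc(OCc3ccccc3)c(OC)c1)O2 | intermediate
16 | [(tert-butyldimethylsilyl)oxy]acetaldehyde | O=CCO[Si](C)(C)C(C)(C)C | starting material
17 | methyl acrylate | C=CC(=O)OC | starting material
18 | methyl 4-[(tert-butyldimethylsilyl)oxy]-3-hydroxy-2-methylidenebutanoate (racemic) | COC(=O)C(=C)C(O)CO[Si](C)(C)C(C)(C)C | intermediate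
19 | methyl 3-(acetyloxy)-4-[(tert-butyldimethylsilyl)oxy]-2-methylidenebutanoate (racemic) | COC(=O)C(=C)C(OC(C)=O)CO[Si](C)(C)C(C)(C)C | intermediate
20 | methyl (2E)-4-[(tert-butyldimethylsilyl)oxy]-2-[(4,4,5,5-tetramethyl-1,3,2-dioxaborolan-2-yl)methyl]but-2-enoate | COC(=O)/C(CB1OC(C)(C)C(C)(C)O1)=C/CO[Si](C)(C)C(C)(C)C | intermediate
21 | methyl (3R)-3-[(R)-Ar1[(4,4,5,5-tetramethyl-1,3,2-dioxaborolan-2-yl)oxy]methyl]-4-[(tert-butyldimethylsilyl)oxy]-2-methylidenebutanoate (not isolated) | C=C(C(=O)OC)[C@H](CO[Si](C)(C)C(C)(C)C)[C@H](c1cc(OC)c2c(c1)[C@H](CO[Si](C)(C)C(C)(C)C)[C@H](c1ccc(OCc3ccccc3)c(OC)c1)O2)OB1OC(C)(C)C(C)(C)O1 | intermediate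
22 | (4R,5R)-5-Ar1-4-{[(tert-butyldimethylsilyl)oxy]methyl}-3-methylideneoxolan-2-one | C=C1C(=O)O[C@@H](c2cc(OC)c3c(c2)[C@H](CO[Si](C)(C)C(C)(C)C)[C@H](c2ccc(OCc4ccccc4)c(OC)c2)O3)[C@H]1CO[Si](C)(C)C(C)(C)C | intermediate
23 | (1R,2R)-1-Ar1-2-{[(tert-butyldimethylsilyl)oxy]methyl}-3-methylidenebutane-1,4-diol | C=C(CO)[C@H](CO[Si](C)(C)C(C)(C)C)[C@H](c1cc(OC)c2c(c1)[C@H](CO[Si](C)(C)C(C)(C)C)[C@H](c1ccc(OCc3ccccc3)c(OC)c1)O2)O | intermediate
24 | (2R,3R)-2-Ar1-3-{[(tert-butyldimethylsilyl)oxy]methyl}-4-methylideneoxolane | C=C1CO[C@@H](c2cc(OC)c3c(c2)[C@H](CO[Si](C)(C)C(C)(C)C)[C@H](c2ccc(OCc4ccccc4)c(OC)c2)O3)[C@H]1CO[Si](C)(C)C(C)(C)C | intermediate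
25 | (3R,6R,7R)-6-Ar1-7-{[(tert-butyldimethylsilyl)oxy]methyl}-1,5-dioxaspiro[2.4]heptane | C1O[C@@]12CO[C@@H](c3cc(OC)c4c(c3)[C@H](CO[Si](C)(C)C(C)(C)C)[C@H](c3ccc(OCc5ccccc5)c(OC)c3)O4)[C@H]2CO[Si](C)(C)C(C)(C)C | intermediate
26 | 1-(benzyloxy)-4-bromo-2-methoxybenzene | COc1cc(Br)ccc1OCc1ccccc1 | starting material
27 | [4-(benzyloxy)-3-methoxyphenyl]magnesium bromide (not isolated) | COc1cc([Mg]Br)ccc1OCc1ccccc1 | intermediate
28 | (3S,4R,5R)-3-[4-(benzyloxy)-3-methoxybenzyl]-5-Ar1-4-{[(tert-butyldimethylsilyl)oxy]methyl}oxolan-3-ol | COc1cc(C[C@@]2(O)CO[C@@H](c3cc(OC)c4c(c3)[C@H](CO[Si](C)(C)C(C)(C)C)[C@H](c3ccc(OCc5ccccc5)c(OC)c3)O4)[C@H]2CO[Si](C)(C)C(C)(C)C)ccc1OCc1ccccc1 | intermediate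
29 | (3S,4R,5R)-3-[4-(benzyloxy)-3-methoxybenzyl]-5-[(2R,3R)-2-[4-(benzyloxy)-3-methoxyphenyl]-3-(hydroxymethyl)-7-methoxy-2,3-dihydro-1-benzofuran-5-yl]-4-(hydroxymethyl)oxolan-3-ol | COc1cc(C[C@@]2(O)CO[C@@H](c3cc(OC)c4c(c3)[C@H](CO)[C@H](c3ccc(OCc5ccccc5)c(OC)c3)O4)[C@H]2CO)ccc1OCc1ccccc1 | intermediate
30 | (3S,4R,5R)-5-[(2R,3R)-2-(4-hydroxy-3-methoxyphenyl)-3-(hydroxymethyl)-7-methoxy-2,3-dihydro-1-benzofuran-5-yl]-3-[(4-hydroxy-3-methoxyphenyl)methyl]-4-(hydroxymethyl)oxolan-3-ol | COc1cc(C[C@@]2(O)CO[C@@H](c3cc(OC)c4c(c3)[C@H](CO)[C@H](c3ccc(O)c(OC)c3)O4)[C@H]2CO)ccc1O | target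

**Step count and risks**
Total: 17 steps. Longest linear sequence: 14 steps (steps 1–7 and 11–17); steps 8–10 make boronate 20.

Steps most likely to fail:

Step 4. The alkoxide base may remove the allylic and benzylic C3–H, which would move the double bond into conjugation before closure or, after closure, epimerise C3 or open the ring by β-elimination of the aryloxide. The fallback separates the two bond formations and closes the ring only after the vinyl group is gone. It sets out from 5 and 6. The same acid-catalysed allylboration is quenched with aqueous NaHCO3 to give 3-{(3S,4R)-4-[4-(benzyloxy)-3-methoxyphenyl]-4-hydroxybut-1-en-3-yl}-4-fluoro-5-methoxybenzonitrile F1. Ozonolysis in CH2Cl2 at −78 °C gives the secondary ozonide of F1, F2, which NaBH4 in MeOH reduces through (2S,3R)-3-[4-(benzyloxy)-3-methoxyphenyl]-2-(5-cyano-2-fluoro-3-methoxyphenyl)-3-hydroxypropanal F3 to 3-{(1R,2R)-1-[4-(benzyloxy)-3-methoxyphenyl]-1,3-dihydroxypropan-2-yl}-4-fluoro-5-methoxybenzonitrile F4. TBSCl and imidazole silylate only the primary hydroxyl, its preferred site, to give 3-{(1R,2R)-1-[4-(benzyloxy)-3-methoxyphenyl]-3-[(tert-butyldimethylsilyl)oxy]-1-hydroxypropan-2-yl}-4-fluoro-5-methoxybenzonitrile F5. NaH in THF at 0 °C then displaces fluoride and gives 13, where the route is rejoined.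

Step 11. The ester-conjugated boronate may add too slowly under the weak acid, and forcing the reaction may erode face selectivity or ionise the electron-rich benzylic carbinol, which would scramble cis and trans. The fallback gives up catalyst control for a metal-mediated Barbier allylation and a separation. It sets out from 18 and 15. NBS and Me2S convert 18 with allylic transposition into methyl (2Z)-2-(bromomethyl)-4-[(tert-butyldimethylsilyl)oxy]but-2-enoate F6. Indium metal in THF–water allylates 15 through a cyclic transition state to the two syn adducts, methyl (3R)-3-[(R)-Ar1(hydroxy)methyl]-4-[(tert-butyldimethylsilyl)oxy]-2-methylidenebutanoate F7 and methyl (3S)-3-[(S)-Ar1(hydroxy)methyl]-4-[(tert-butyldimethylsilyl)oxy]-2-methylidenebutanoate F8. A trace of pyridinium tosylate lactonises them to 22 and to (4S,5S)-5-Ar1-4-{[(tert-butyldimethylsilyl)oxy]methyl}-3-methylideneoxolan-2-one F9. The two cis lactones are diastereomers and are separated by chromatography; 22 rejoins the route.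

Step 15. Magnesium halide may isomerise the 2,2-disubstituted epoxide to an aldehyde (Meinwald rearrangement) or open it to a bromohydrin faster than the aryl copper species attacks the hindered CH2. The fallback replaces the organometallic opening by a nickel-catalysed reductive coupling of the two electrophiles. It sets out from 25 and 26, with NiBr2(dme), 4,4'-di-tert-butyl-2,2'-bipyridine, NaI, Mn powder and Et3N·HCl in DMPU at rt. Iodide opens the epoxide at CH2 to (3S,4R,5R)-5-Ar1-3-(iodomethyl)-4-{[(tert-butyldimethylsilyl)oxy]methyl}oxolan-3-ol F10, whose primary C–I bond enters the nickel cycle and is joined to the aryl bromide to give 28 directly.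

**Further compounds**
F1 | step 4 | 3-{(3S,4R)-4-[4-(benzyloxy)-3-methoxyphenyl]-4-hydroxybut-1-en-3-yl}-4-fluoro-5-methoxybenzonitrile | N#Cc1cc(OC)c(F)c(c1)[C@H](C=C)[C@H](c1ccc(OCc2ccccc2)c(OC)c1)O
F2 | step 4 | secondary ozonide of F1 (1,2,4-trioxolan-3-yl in place of ethenyl, both epimers at the trioxolane carbon) | N#Cc1cc(OC)c(F)c(c1)[C@H](C1OCOO1)[C@H](c1ccc(OCc2ccccc2)c(OC)c1)O
F3 | step 4 | (2S,3R)-3-[4-(benzyloxy)-3-methoxyphenyl]-2-(5-cyano-2-fluoro-3-methoxyphenyl)-3-hydroxypropanal | N#Cc1cc(OC)c(F)c(c1)[C@H](C=O)[C@H](c1ccc(OCc2ccccc2)c(OC)c1)O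
F4 | step 4 | 3-{(1R,2R)-1-[4-(benzyloxy)-3-methoxyphenyl]-1,3-dihydroxypropan-2-yl}-4-fluoro-5-methoxybenzonitrile | N#Cc1cc(OC)c(F)c(c1)[C@H](CO)[C@H](c1ccc(OCc2ccccc2)c(OC)c1)O
F5 | step 4 | 3-{(1R,2R)-1-[4-(benzyloxy)-3-methoxyphenyl]-3-[(tert-butyldimethylsilyl)oxy]-1-hydroxypropan-2-yl}-4-fluoro-5-methoxybenzonitrile | N#Cc1cc(OC)c(F)c(c1)[C@H](CO[Si](C)(C)C(C)(C)C)[C@H](c1ccc(OCc2ccccc2)c(OC)c1)O
F6 | step 11 | methyl (2Z)-2-(bromomethyl)-4-[(tert-butyldimethylsilyl)oxy]but-2-enoate | COC(=O)/C(CBr)=C/CO[Si](C)(C)C(C)(C)C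
F7 | step 11 | methyl (3R)-3-[(R)-Ar1(hydroxy)methyl]-4-[(tert-butyldimethylsilyl)oxy]-2-methylidenebutanoate | C=C(C(=O)OC)[C@H](CO[Si](C)(C)C(C)(C)C)[C@H](c1cc(OC)c2c(c1)[C@H](CO[Si](C)(C)C(C)(C)C)[C@H](c1ccc(OCc3ccccc3)c(OC)c1)O2)O
F8 | step 11 | methyl (3S)-3-[(S)-Ar1(hydroxy)methyl]-4-[(tert-butyldimethylsilyl)oxy]-2-methylidenebutanoate | C=C(C(=O)OC)[C@@H](CO[Si](C)(C)C(C)(C)C)[C@@H](c1cc(OC)c2c(c1)[C@H](CO[Si](C)(C)C(C)(C)C)[C@H](c1ccc(OCc3ccccc3)c(OC)c1)O2)O
F9 | step 11 | (4S,5S)-5-Ar1-4-{[(tert-butyldimethylsilyl)oxy]methyl}-3-methylideneoxolan-2-one | C=C1C(=O)O[C@H](c2cc(OC)c3c(c2)[C@H](CO[Si](C)(C)C(C)(C)C)[C@H](c2ccc(OCc4ccccc4)c(OC)c2)O3)[C@@H]1CO[Si](C)(C)C(C)(C)C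
F10 | step 15 | (3S,4R,5R)-5-Ar1-3-(iodomethyl)-4-{[(tert-butyldimethylsilyl)oxy]methyl}oxolan-3-ol | IC[C@@]1(O)CO[C@@H](c2cc(OC)c3c(c2)[C@H](CO[Si](C)(C)C(C)(C)C)[C@H](c2ccc(OCc4ccccc4)c(OC)c2)O3)[C@H]1CO[Si](C)(C)C(C)(C)C
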